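**Retrosynthetic overview**
1. Target 20 ⇐ 19 by a singlet-oxygen ene reaction (C5–OOH, C4=C15). 19 ⇐ bicyclic silyl enol ether 14 by C7 protonation, C8 reduction and acetylation.
2. 14 ⇐ acyclic allene–silyloxytriene 13 by one intramolecular [4+2]. The C5–C10 and C6–C7 bonds form together, so ring A (the tether ring, keeping the allene bond as C4=C5) and ring B (the cycloaddition ring) close in the same operation.
3. 13 ⇐ geranyl acetate 1 (C1–C3, C8–C10, C14) + 1-bromobut-2-yne 4 (C4–C6, C15) + methyl 2-(bromomethyl)acrylate 10 (C7, C11–C13, OMe) + angelic acid 8.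
4. C3 is the only centre set by a catalyst; C10, C7, C8 and C5 are relayed from it.

Assumption: the SMILES is read as methyl (3R,5S,7R,8R,10R)-8-acetoxy-3-angeloyloxy-5-hydroperoxyeudesma-4(15),11(13)-dien-12-oate (3α-OAng, 5α-OOH, 7β side chain, 8β-OAc, 10β-Me). Eudesmane numbering is used throughout and angeloyl means (2Z)-2-methylbut-2-enoyl.

**Step 1**
Reactants: 1 geranyl acetate
Product: 3 (2E)-3-methyl-6-oxohex-2-en-1-yl acetate, via secondary ozonide 2 (not isolated)
Conditions: O3 (1.0 equiv), CH2Cl2, −78 °C; then Me2S, −78 °C to rt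
Reagents that add atoms: ozone, [O-][O+]=O
Why: Criegee ozonolysis cleaves the electron-rich 6,7-alkene much faster than the 2,3-alkene, which is deactivated by the allylic acetate, and Me2S reduces the ozonide to the aldehyde; no stereocentre is formed.

**Step 2**
Reactants: 3 (2E)-3-methyl-6-oxohex-2-en-1-yl acetate; 4 1-bromobut-2-yne
Product: 6 (2E,6R)-3,7-dimethylnona-2,7,8-triene-1,6-diol, via trimethylsilyl ether 5 (not isolated)
Conditions: CrCl2 (10 mol %), chiral tridentate 1,8-bis(oxazolinyl)carbazole ligand (10 mol %, the enantiomer giving Si-face addition), i-Pr2NEt (30 mol %), Mn powder, Me3SiCl, THF, rt; then K2CO3, MeOH, rt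
Reagents that add atoms: none
Why: Catalytic enantioselective Nozaki–Hiyama allenylation, in which the 2-butynylchromium species adds SE2′ through a cyclic transition state to the Si face of the aldehyde under ligand control to set the carbinol centre as R (C3 of the target), the γ-methyl group steering the reaction to the allenyl rather than the homopropargyl alcohol, after which K2CO3/MeOH removes the silyl and acetyl groups in the same flask.

**Step 3**
Reactants: 6 (2E,6R)-3,7-dimethylnona-2,7,8-triene-1,6-diol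
Product: 7 (2E,6R)-6-hydroxy-3,7-dimethylnona-2,7,8-trienal
Conditions: TEMPO (10 mol %), PhI(OAc)2, CH2Cl2, rt
Reagents that add atoms: none
Why: Oxoammonium (TEMPO) oxidation is selective for the primary allylic alcohol over the secondary α-allenic alcohol and leaves the E-alkene and the stereocentre untouched.

**Step 4**
Reactants: 7 (2E,6R)-6-hydroxy-3,7-dimethylnona-2,7,8-trienal; 8 angelic acid
Product: 9 (4R,7E)-3,7-dimethyl-9-oxonona-1,2,7-trien-4-yl (2Z)-2-methylbut-2-enoate
Conditions: 2,4,6-trichlorobenzoyl chloride, Et3N, toluene, rt; then DMAP, rt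
Reagents that add atoms: none
Why: Yamaguchi esterification through the mixed anhydride acylates the alcohol with retention at carbon and avoids the Z-to-E isomerisation (angelate to tiglate) seen with acid chlorides or carbodiimides.

**Step 5**
Reactants: 9 (4R,7E)-3,7-dimethyl-9-oxonona-1,2,7-trien-4-yl (2Z)-2-methylbut-2-enoate; 10 methyl 2-(bromomethyl)prop-2-enoate
Product: 11 methyl (5E,9R)-9-angeloyloxy-4-hydroxy-6,10-dimethyl-2-methylidenedodeca-5,10,11-trienoate
Conditions: Zn dust, THF/sat. aq NH4Cl, 0 °C to rt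
Reagents that add atoms: none
Why: Zinc Barbier 2-(alkoxycarbonyl)allylation adds 1,2 to the enal and brings in the complete acrylate side chain (C7, C11–C13); the new carbinol centre forms as a mixture that is erased in step 6.

**Step 6**
Reactants: 11 methyl (5E,9R)-9-angeloyloxy-4-hydroxy-6,10-dimethyl-2-methylidenedodeca-5,10,11-trienoate
Product: 12 methyl (5E,9R)-9-angeloyloxy-6,10-dimethyl-2-methylidene-4-oxododeca-5,10,11-trienoate
Conditions: MnO2 (activated, excess), CH2Cl2, rt
Reagents that add atoms: none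
Why: MnO2 oxidises the allylic alcohol under neutral conditions, so the base-labile β,γ-unsaturated keto ester is not isomerised into conjugation.

**Step 7**
Reactants: 12 methyl (5E,9R)-9-angeloyloxy-6,10-dimethyl-2-methylidene-4-oxododeca-5,10,11-trienoate
Product: 13 methyl (3Z,5E,9R)-9-angeloyloxy-4-(tert-butyldimethylsilyloxy)-6,10-dimethyl-2-methylidenedodeca-3,5,10,11-tetraenoate
Conditions: TBSOTf, Et3N, CH2Cl2, −78 °C
Reagents that add atoms: tert-butyldimethylsilyl trifluoromethanesulfonate, CC(C)(C)[Si](C)(C)OS(=O)(=O)C(F)(F)F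
Why: Soft enolisation removes the doubly activated proton between the ketone and the acrylate and gives the cross-conjugated 2-silyloxydiene as the Z enol ether, which puts the acrylate outside and hydrogen inside on the diene terminus.

**Step 8**
Reactants: 13 methyl (3Z,5E,9R)-9-angeloyloxy-4-(tert-butyldimethylsilyloxy)-6,10-dimethyl-2-methylidenedodeca-3,5,10,11-tetraenoate
Product: 14 methyl (3R,7S,10R)-3-angeloyloxy-8-(tert-butyldimethylsilyloxy)eudesma-4,8,11(13)-trien-12-oate
Conditions: toluene (0.005 M), BHT (cat.), 130–150 °C, sealed tube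
Reagents that add atoms: none
Why: Proposed new method: an intramolecular Diels–Alder reaction of the 2-silyloxydiene with the distal C=CH2 bond of the 1,1-disubstituted allene (the proximal bond would have to join two fully substituted carbons) closes rings A and B together and leaves the retained allene bond as the tetrasubstituted C4=C5 alkene; a half-chair tether with the C3 angelate pseudoaxial (avoiding A(1,2) strain with the C4 methyl) sets the quaternary C10 methyl trans to the C3 oxygen, and suprafacial addition to the E,Z-diene puts the C7 side chain trans to that methyl (7α, corrected in step 9); the closest known reaction types are thermal intramolecular Diels–Alder reactions of allenyl ethers at the terminal allene bond, intramolecular Diels–Alder reactions of 2-silyloxydienes, and rhodium-catalysed diene–allene [4+2] cycloadditions.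

**Step 9**
Reactants: 14 methyl (3R,7S,10R)-3-angeloyloxy-8-(tert-butyldimethylsilyloxy)eudesma-4,8,11(13)-trien-12-oate
Product: 17 methyl (3R,7R,10R)-3-angeloyloxy-8-oxoeudesma-4,11(13)-dien-12-oate, via C9 enolate 15 (not isolated), via C7 dienolate 16 (not isolated)
Conditions: TBAF (1.05 equiv), THF (0.02 M), −78 to −20 °C; then AcOH, −78 °C
Reagents that add atoms: none
Why: Fluoride cleaves the silyl enol ether, the enolate equilibrates by proton transfer to the more stable conjugated C7 dienolate, and kinetic α-protonation (deconjugative protonation) from the axial α face, anti to the C10 methyl, gives the equatorial 7β side chain (7R) while keeping the exocyclic acrylate double bond.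

**Step 10**
Reactants: 17 methyl (3R,7R,10R)-3-angeloyloxy-8-oxoeudesma-4,11(13)-dien-12-oate
Product: 18 methyl (3R,7R,8R,10R)-3-angeloyloxy-8-hydroxyeudesma-4,11(13)-dien-12-oate
Conditions: NaBH4, CeCl3·7H2O, MeOH, −78 °C; cold neutral work-up
Reagents that add atoms: none
Why: Luche reduction delivers hydride to C8 from the α face because the β (axial) trajectory is blocked by the syn-axial C10 methyl, giving the axial 8β alcohol (8R) cis to the C7 side chain, and CeCl3 suppresses conjugate reduction of the acrylate.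

**Step 11**
Reactants: 18 methyl (3R,7R,8R,10R)-3-angeloyloxy-8-hydroxyeudesma-4,11(13)-dien-12-oate
Product: 19 methyl (3R,7R,8R,10R)-8-acetoxy-3-angeloyloxyeudesma-4,11(13)-dien-12-oate
Conditions: Ac2O, DMAP, pyridine, CH2Cl2, 0 °C to rt
Reagents that add atoms: acetic anhydride, CC(=O)OC(C)=O
Why: DMAP-catalysed acetylation traps the axial alcohol before it can lactonise onto the cis acrylate ester; no stereocentre changes.

**Step 12**
Reactants: 19 methyl (3R,7R,8R,10R)-8-acetoxy-3-angeloyloxyeudesma-4,11(13)-dien-12-oate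
Product: 20 methyl (3R,5S,7R,8R,10R)-8-acetoxy-3-angeloyloxy-5-hydroperoxyeudesma-4(15),11(13)-dien-12-oate
Conditions: O2, visible light, tetraphenylporphyrin (cat.), CH2Cl2, −20 °C
Reagents that add atoms: dioxygen, O=O
Why: Schenck ene reaction in which singlet oxygen attacks the only electron-rich alkene at C5 from the α face opposite the angular methyl and abstracts hydrogen from the C15 methyl geminal to the ester-bearing allylic carbon (geminal directing effect of an allylic oxygen substituent), giving the 5α-hydroperoxide (5S) and the 4(15)-alkene.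

**Compound list**
1 | geranyl acetate, (2E)-3,7-dimethylocta-2,6-dien-1-yl acetate | CC(C)=CCC/C(C)=C/COC(C)=O | starting material
2 | (2E)-5-(5,5-dimethyl-1,2,4-trioxolan-3-yl)-3-methylpent-2-en-1-yl acetate (secondary ozonide) | CC1(C)OOC(CC/C(C)=C/COC(C)=O)O1 | intermediate
3 | (2E)-3-methyl-6-oxohex-2-en-1-yl acetate | O=CCC/C(C)=C/COC(C)=O | intermediate
4 | 1-bromobut-2-yne | CC#CCBr | starting material
5 | (2E,6R)-3,7-dimethyl-6-(trimethylsilyloxy)nona-2,7,8-trien-1-yl acetate | C=C=C(C)[C@H](O[Si](C)(C)C)CC/C(C)=C/COC(C)=O | intermediate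
6 | (2E,6R)-3,7-dimethylnona-2,7,8-triene-1,6-diol | C=C=C(C)[C@H](O)CC/C(C)=C/CO | intermediate
7 | (2E,6R)-6-hydroxy-3,7-dimethylnona-2,7,8-trienal | C=C=C(C)[C@H](O)CC/C(C)=C/C=O | intermediate
8 | angelic acid, (2Z)-2-methylbut-2-enoic acid | C/C=C(/C)C(=O)O | starting material
9 | (4R,7E)-3,7-dimethyl-9-oxonona-1,2,7-trien-4-yl (2Z)-2-methylbut-2-enoate | C=C=C(C)[C@H](OC(=O)/C(C)=C\C)CC/C(C)=C/C=O | intermediate
10 | methyl 2-(bromomethyl)prop-2-enoate | C=C(CBr)C(=O)OC | starting material
11 | methyl (5E,9R)-9-angeloyloxy-4-hydroxy-6,10-dimethyl-2-methylidenedodeca-5,10,11-trienoate (both C4 epimers) | C=C=C(C)[C@H](OC(=O)/C(C)=C\C)CC/C(C)=C/C(O)CC(=C)C(=O)OC | intermediate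
12 | methyl (5E,9R)-9-angeloyloxy-6,10-dimethyl-2-methylidene-4-oxododeca-5,10,11-trienoate | C=C=C(C)[C@H](OC(=O)/C(C)=C\C)CC/C(C)=C/C(=O)CC(=C)C(=O)OC | intermediate
13 | methyl (3Z,5E,9R)-9-angeloyloxy-4-(tert-butyldimethylsilyloxy)-6,10-dimethyl-2-methylidenedodeca-3,5,10,11-tetraenoate | C=C=C(C)[C@H](OC(=O)/C(C)=C\C)CC/C(C)=C/C(O[Si](C)(C)C(C)(C)C)=C/C(=C)C(=O)OC | intermediate
14 | methyl (3R,7S,10R)-3-angeloyloxy-8-(tert-butyldimethylsilyloxy)eudesma-4,8,11(13)-trien-12-oate (3α-OAng; 7α side chain; 10β-Me) | C=C(C(=O)OC)[C@@H]1CC2=C(C)[C@H](OC(=O)/C(C)=C\C)CC[C@]2(C)C=C1O[Si](C)(C)C(C)(C)C | intermediate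
15 | tetrabutylammonium (3R,7S,10R)-3-angeloyloxy-12-methoxy-12-oxoeudesma-4,8,11(13)-trien-8-olate (C8=C9 enolate) | C=C(C(=O)OC)[C@@H]1CC2=C(C)[C@H](OC(=O)/C(C)=C\C)CC[C@]2(C)C=C1[O-].CCCC[N+](CCCC)(CCCC)CCCC | intermediate
16 | tetrabutylammonium (3R,10R)-3-angeloyloxy-12-methoxy-12-oxoeudesma-4,7,11(13)-trien-8-olate (C7=C8 dienolate) | C=C(C(=O)OC)C=1CC2=C(C)[C@H](OC(=O)/C(C)=C\C)CC[C@]2(C)CC=1[O-].CCCC[N+](CCCC)(CCCC)CCCC | intermediate
17 | methyl (3R,7R,10R)-3-angeloyloxy-8-oxoeudesma-4,11(13)-dien-12-oate | C=C(C(=O)OC)[C@H]1CC2=C(C)[C@H](OC(=O)/C(C)=C\C)CC[C@]2(C)CC1=O | intermediate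
18 | methyl (3R,7R,8R,10R)-3-angeloyloxy-8-hydroxyeudesma-4,11(13)-dien-12-oate | C=C(C(=O)OC)[C@H]1CC2=C(C)[C@H](OC(=O)/C(C)=C\C)CC[C@]2(C)C[C@H]1O | intermediate
19 | methyl (3R,7R,8R,10R)-8-acetoxy-3-angeloyloxyeudesma-4,11(13)-dien-12-oate | C=C(C(=O)OC)[C@H]1CC2=C(C)[C@H](OC(=O)/C(C)=C\C)CC[C@]2(C)C[C@H]1OC(C)=O | intermediate
20 | methyl (3R,5S,7R,8R,10R)-8-acetoxy-3-angeloyloxy-5-hydroperoxyeudesma-4(15),11(13)-dien-12-oate | C=C(C(=O)OC)[C@H]1C[C@@]2(OO)C(=C)[C@H](OC(=O)/C(C)=C\C)CC[C@]2(C)C[C@H]1OC(C)=O | target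

**Step count and risks**
Total steps: 12. Longest linear sequence: 12 (from geranyl acetate 1).

Most likely to fail, first: step 8. The diene carries an inside methyl and the dienophile is an unactivated allene, so the cycloaddition may be slow enough for a [1,5]-hydrogen shift of the diene to compete, and the C3-to-C10 relay may be only moderate. The fallback sets out from 13 and comes back at 14. It replaces the uncatalysed pericyclic closure by a metal-templated stepwise [4+2] with [Rh(cod)Cl]2 and tris(1,1,1,3,3,3-hexafluoropropan-2-yl) phosphite in toluene at 60–80 °C. Monovalent rhodium first couples the diene terminus with the terminal allene bond to a rhodacycle and then closes the second bond by reductive elimination, at a temperature below that of the hydrogen shift. It makes no new compound.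

Second: step 9. The naked enolate can add to the acrylate of another molecule, equilibration to the C7 dienolate may be incomplete, and some γ-protonation would give the conjugated isomer. The fallback sets out from 14 and comes back at 17. HF·pyridine in THF cleaves the enol ether to the 7α-epimeric ketone methyl (3R,7S,10R)-3-angeloyloxy-8-oxoeudesma-4,11(13)-dien-12-oate F1. DBU in CH2Cl2 then drives F1 deliberately into the thermodynamic sink, the conjugated enone methyl (3R,10R)-3-angeloyloxy-8-oxoeudesma-4,7(11)-dien-12-oate F2. γ-Deprotonation of F2 with LDA/HMPA in THF at −78 °C gives the lithium dienolate lithium (3R,10R)-3-angeloyloxy-12-methoxy-12-oxoeudesma-4,7,11(13)-trien-8-olate F3, and an acetic acid quench at −78 °C (classical deconjugative α-protonation, axial from the α face) returns 17.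

Third: step 12. Hydrogen abstraction from C6 would give the 4-hydroperoxy-5-ene isomer, and the pseudoaxial 3α-angelate partly shields the α face. The fallback sets out from 19 and comes back at 20. Dimethyldioxirane in acetone at 0 °C epoxidises the tetrasubstituted alkene anti to the angular methyl to give methyl (3R,4R,5S,7R,8R,10R)-8-acetoxy-3-angeloyloxy-4α,5α-epoxyeudesm-11(13)-en-12-oate F4. Diethylaluminium 2,2,6,6-tetramethylpiperidide in toluene at 0 °C removes a C15 methyl proton syn to the epoxide and gives the tertiary allylic alcohol methyl (3R,5S,7R,8R,10R)-8-acetoxy-3-angeloyloxy-5-hydroxyeudesma-4(15),11(13)-dien-12-oate F5. Perhydrolysis of F5 with 50 % H2O2 and catalytic H2SO4 in Et2O at 0 °C then captures the allylic cation at the tertiary C5 from the α face and gives 20.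

**Further compounds**
F0 | step 8 | none | none
F1 | step 9 | methyl (3R,7S,10R)-3-angeloyloxy-8-oxoeudesma-4,11(13)-dien-12-oate | C=C(C(=O)OC)[C@@H]1CC2=C(C)[C@H](OC(=O)/C(C)=C\C)CC[C@]2(C)CC1=O
F2 | step 9 | methyl (3R,10R)-3-angeloyloxy-8-oxoeudesma-4,7(11)-dien-12-oate | COC(=O)C(C)=C1CC2=C(C)[C@H](OC(=O)/C(C)=C\C)CC[C@]2(C)CC1=O
F3 | step 9 | lithium (3R,10R)-3-angeloyloxy-12-methoxy-12-oxoeudesma-4,7,11(13)-trien-8-olate | [Li+].C=C(C(=O)OC)C=1CC2=C(C)[C@H](OC(=O)/C(C)=C\C)CC[C@]2(C)CC=1[O-]
F4 | step 12 | methyl (3R,4R,5S,7R,8R,10R)-8-acetoxy-3-angeloyloxy-4α,5α-epoxyeudesm-11(13)-en-12-oate | C=C(C(=O)OC)[C@H]1C[C@@]2(O3)[C@@]3(C)[C@H](OC(=O)/C(C)=C\C)CC[C@]2(C)C[C@H]1OC(C)=O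
F5 | step 12 | methyl (3R,5S,7R,8R,10R)-8-acetoxy-3-angeloyloxy-5-hydroxyeudesma-4(15),11(13)-dien-12-oate | C=C(C(=O)OC)[C@H]1C[C@@]2(O)C(=C)[C@H](OC(=O)/C(C)=C\C)CC[C@]2(C)C[C@H]1OC(C)=O
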